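**Retrosynthetic overview**

1. Target 27 ← diol 24 (angeloylation of O8) ← ketone 22 (1,3-anti reduction at C8). Germacranolide numbering is used: lactone O on C6, C12 lactone carbonyl, C13 exo-methylene carbon, C14 and C15 the methyls on C10 and C4.
2. Key disconnection C9–C10: 22 ← bromo ketone 20 by a SmI2-induced Reformatsky-type aldol closure of the ten-membered carbocycle. The enabling feature is the aldol pattern C8(O)–C9H2–C10(OH)(CH3) inside the ten-membered ring, with the E C1=C2–C10 methyl enone as acceptor; the cis-fused γ-lactone on C6/C7 and the Z C4=C5 bond fold the two arms toward each other.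
3. 20 ← lactone 16 ← lactol 9 + allyl bromide 13 by indium Barbier allylation and lactonisation (C6–C7 bond, lactone ring, C6 and C7 stereocentres).
4. 9 ← methyl propiolate + acrolein (asymmetric alkynylation sets C3; syn-carbocupration to the butenolide fixes 4Z; cross-metathesis adds the masked enone). 13 ← methyl acrylate + glyceraldehyde acetonide (Morita–Baylis–Hillman, then allylic bromide).
5. Ring order: γ-lactone first (step 7), ten-membered carbocycle second (step 12).

Key step: step 12

Assumptions: aldehyde 11 is taken as a commercial chiral-pool compound (it also derives from L-ascorbic acid), and the ProPhenol antipode in step 1 is the one that gives Si-face addition (written here as S,S).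

**Step 1**
Reactants: 1 methyl propiolate; 2 acrolein
Product: 4 methyl (4R)-4-hydroxyhex-5-en-2-ynoate, via zinc alkynylide 3 (not isolated)
Conditions: (S,S)-ProPhenol (20 mol %), Me2Zn (3 equiv), Ph3PO (40 mol %), toluene, 0 °C; aq. NH4Cl
Reagents that add atoms: none
Why: The dinuclear zinc–ProPhenol catalyst should deliver the alkynylzinc 3 to the Si face of the enal (catalytic asymmetric alkynylation of an aldehyde) and so set the carbinol that becomes C3 as R.

**Step 2**
Reactants: 4 methyl (4R)-4-hydroxyhex-5-en-2-ynoate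
Product: 6 (5R)-5-ethenyl-4-methylfuran-2(5H)-one, via Z-hydroxy enoate 5 (not isolated)
Conditions: Me2CuLi (2.5 equiv), THF, −78 °C; aq. NH4Cl, then AcOH (cat.), rt
Reagents that add atoms: lithium dimethylcuprate, [Li+].C[Cu-]C
Why: Conjugate addition of the cuprate to the ynoate is a syn carbocupration and the alkenylcopper is protonated with retention, so the (Z)-β-methyl enoate 5 forms and its cis-disposed hydroxyl lactonises to the butenolide, which locks the later C4=C5 bond as Z while C3 is untouched.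

**Step 3**
Reactants: 6 (5R)-5-ethenyl-4-methylfuran-2(5H)-one; 7 2-ethenyl-2-methyl-1,3-dioxolane
Product: 8 (5R)-4-methyl-5-[(E)-2-(2-methyl-1,3-dioxolan-2-yl)ethenyl]furan-2(5H)-one
Conditions: 7 (5 equiv), second-generation Hoveyda–Grubbs catalyst (5 mol %), CH2Cl2, 40 °C
Reagents that add atoms: none
Why: Olefin cross-metathesis engages only the monosubstituted vinyl group (the conjugated trisubstituted ring olefin is inert), and the excess of the hindered partner 7 should give the E C1=C2 bond with C10 masked as its ketal.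

**Step 4**
Reactants: 8 (5R)-4-methyl-5-[(E)-2-(2-methyl-1,3-dioxolan-2-yl)ethenyl]furan-2(5H)-one
Product: 9 (5R)-4-methyl-5-[(E)-2-(2-methyl-1,3-dioxolan-2-yl)ethenyl]-2,5-dihydrofuran-2-ol (lactol; both anomers)
Conditions: i-Bu2AlH (1.1 equiv), CH2Cl2, −78 °C; aq. potassium sodium tartrate
Reagents that add atoms: none
Why: i-Bu2AlH reduction of a lactone at −78 °C stops at the aluminium lactolate, so the lactol is obtained as a masked (Z)-γ-hydroxy enal that cannot isomerise to the E enal.

**Step 5**
Reactants: 10 methyl acrylate; 11 (S)-2,2-dimethyl-1,3-dioxolane-4-carbaldehyde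
Product: 12 methyl 2-{[(4S)-2,2-dimethyl-1,3-dioxolan-4-yl](hydroxy)methyl}prop-2-enoate (both carbinol epimers)
Conditions: DABCO (0.5 equiv), dioxane/H2O (1:1), rt
Reagents that add atoms: none
Why: The Morita–Baylis–Hillman reaction of an acrylate with an α-alkoxy aldehyde is reliable, and the new carbinol centre is formed without control because it becomes sp2 in step 6.

**Step 6**
Reactants: 12 methyl 2-{[(4S)-2,2-dimethyl-1,3-dioxolan-4-yl](hydroxy)methyl}prop-2-enoate
Product: 13 methyl (2Z)-2-(bromomethyl)-3-[(4R)-2,2-dimethyl-1,3-dioxolan-4-yl]prop-2-enoate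
Conditions: NBS (1.3 equiv), Me2S (1.5 equiv), CH2Cl2, 0 °C to rt
Reagents that add atoms: N-bromosuccinimide, BrN1C(=O)CCC1=O
Why: The bromosulfonium reagent formed from NBS and Me2S (Corey–Kim type) converts Baylis–Hillman alcohols into the rearranged, thermodynamically favoured (Z)-2-(bromomethyl)alk-2-enoates (SN2′) without acid that would cleave the acetonide; the dioxolane centre is unchanged in space (its descriptor changes only by priority).

**Step 7**
Reactants: 9 (5R)-4-methyl-5-[(E)-2-(2-methyl-1,3-dioxolan-2-yl)ethenyl]-2,5-dihydrofuran-2-ol; 13 methyl (2Z)-2-(bromomethyl)-3-[(4R)-2,2-dimethyl-1,3-dioxolan-4-yl]prop-2-enoate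
Product: 16 (4R,5R)-4-[(4R)-2,2-dimethyl-1,3-dioxolan-4-yl]-5-[(1Z,3R,4E)-3-hydroxy-2-methyl-5-(2-methyl-1,3-dioxolan-2-yl)penta-1,4-dienyl]-3-methylideneoxolan-2-one, via allylindium dibromide 14 (not isolated), via open hydroxy ester 15 (not isolated)
Conditions: indium powder (1.5 equiv), THF/H2O (3:1), rt; then PPTS (5 mol %), benzene, 40 °C
Reagents that add atoms: none
Why: Indium-mediated Barbier allylation of the ring-opened hydroxy enal by the 2-(alkoxycarbonyl)allyl reagent 14 should pass through a chair transition state with the cis-disposed γ-substituent axial (syn adduct 15, hence the cis-fused lactone after loss of methanol), and the dioxolane stereocentre next to the reacting carbon (H in the plane of the double bond, C8–C9 bond anti to the incoming aldehyde) is expected to direct the reagent to the Si face of the aldehyde, which sets 6R and the C7 configuration of the target.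

**Step 8**
Reactants: 16 (4R,5R)-4-[(4R)-2,2-dimethyl-1,3-dioxolan-4-yl]-5-[(1Z,3R,4E)-3-hydroxy-2-methyl-5-(2-methyl-1,3-dioxolan-2-yl)penta-1,4-dienyl]-3-methylideneoxolan-2-one
Product: 17 (4R,5R)-5-[(1Z,3R,4E)-3-acetoxy-2-methyl-5-(2-methyl-1,3-dioxolan-2-yl)penta-1,4-dienyl]-4-[(4R)-2,2-dimethyl-1,3-dioxolan-4-yl]-3-methylideneoxolan-2-one
Conditions: Ac2O, pyridine, DMAP (cat.), CH2Cl2, 0 °C
Reagents that add atoms: acetic anhydride, CC(=O)OC(C)=O
Why: Acylation of the only free hydroxyl under standard nucleophilic catalysis installs the C3 acetate of the target without touching any stereocentre.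

**Step 9**
Reactants: 17 (4R,5R)-5-[(1Z,3R,4E)-3-acetoxy-2-methyl-5-(2-methyl-1,3-dioxolan-2-yl)penta-1,4-dienyl]-4-[(4R)-2,2-dimethyl-1,3-dioxolan-4-yl]-3-methylideneoxolan-2-one
Product: 18 (4S,5R)-5-[(1Z,3R,4E)-3-acetoxy-2-methyl-6-oxohepta-1,4-dienyl]-4-[(1R)-1,2-dihydroxyethyl]-3-methylideneoxolan-2-one
Conditions: AcOH/THF/H2O (3:1:1), 40 °C
Reagents that add atoms: water, O
Why: Acid-catalysed acetal hydrolysis should cleave the allylic dioxolane ketal and the terminal acetonide while the allylic acetate and the lactone survive, which unveils the C10 methyl enone and the C8/C9 diol.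

**Step 10**
Reactants: 18 (4S,5R)-5-[(1Z,3R,4E)-3-acetoxy-2-methyl-6-oxohepta-1,4-dienyl]-4-[(1R)-1,2-dihydroxyethyl]-3-methylideneoxolan-2-one
Product: 19 (4S,5R)-5-[(1Z,3R,4E)-3-acetoxy-2-methyl-6-oxohepta-1,4-dienyl]-4-[(1R)-2-bromo-1-hydroxyethyl]-3-methylideneoxolan-2-one
Conditions: CBr4 (1.2 equiv), PPh3 (1.25 equiv), CH2Cl2, −20 to 0 °C
Reagents that add atoms: tetrabromomethane, BrC(Br)(Br)Br
Why: The Appel reaction is selective for the primary hydroxyl of a 1,2-diol at low temperature and gives the bromohydrin with the C8 carbinol untouched.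

**Step 11**
Reactants: 19 (4S,5R)-5-[(1Z,3R,4E)-3-acetoxy-2-methyl-6-oxohepta-1,4-dienyl]-4-[(1R)-2-bromo-1-hydroxyethyl]-3-methylideneoxolan-2-one
Product: 20 (4R,5R)-5-[(1Z,3R,4E)-3-acetoxy-2-methyl-6-oxohepta-1,4-dienyl]-4-(bromoacetyl)-3-methylideneoxolan-2-one
Conditions: Dess–Martin periodinane, NaHCO3, CH2Cl2, 0 °C to rt
Reagents that add atoms: none
Why: Buffered Dess–Martin oxidation of the secondary alcohol gives the α-bromo ketone under neutral conditions that should neither epimerise C7 nor eliminate the β-acyloxy (lactone) oxygen.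

**Step 12**
Reactants: 20 (4R,5R)-5-[(1Z,3R,4E)-3-acetoxy-2-methyl-6-oxohepta-1,4-dienyl]-4-(bromoacetyl)-3-methylideneoxolan-2-one
Product: 22 (3R,6R,7R,10R)-3-acetoxy-10-hydroxy-8-oxogermacra-1(2),4,11(13)-trien-12,6-olide (1E,4Z), via samarium enolate 21 (not isolated)
Conditions: SmI2 (2.2 equiv), THF, −78 °C, slow addition of 20 (final 0.002 M), then −78 to −40 °C; pH 7 phosphate buffer
Reagents that add atoms: none
Why: SmI2 reduces the C9–Br bond of the α-bromo ketone by two single-electron transfers at −78 °C and gives the O-bound trivalent samarium enolate 21 regiospecifically at C9, which adds in Reformatsky fashion to the C10 carbonyl of the E methyl enone through a samarium-bridged chair (Zimmerman–Traxler) transition state. The closest known reaction type is the SmI2-promoted intramolecular Reformatsky (aldol) cyclisation of α-halo carbonyl compounds onto aldehydes and ketones, which has been used to close medium carbocycles and macrolides. The ten-membered carbocycle closes in the 10-(enolendo)-exo-trig mode, whereas attack of C9 on the lactone carbonyl or on C13 would be five-membered enolendo closures that are stereoelectronically disfavoured. The new stereocentre C10 is under substrate control: the cis-fused lactone holds the C6 and C7 arms on one face, the 4Z and 1E double bonds fix the shape of the tether, and in the chelated chair the alkenyl arm C1 should sit equatorial and the methyl group axial, so C9 is expected to reach the Re face of the ketone and give 10R. The step needs chemoselectivity for the C–Br bond over the enone, the allylic acetate and the α-methylene lactone, which the much faster reduction of α-halo ketones at −78 °C without additives should secure, and 1,2- rather than 1,4-addition, which the hard, chelating samarium enolate should secure. High dilution and a cold buffered quench protect the β-hydroxy ketone from retro-aldol cleavage and C7 from epimerisation.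

**Step 13**
Reactants: 22 (3R,6R,7R,10R)-3-acetoxy-10-hydroxy-8-oxogermacra-1(2),4,11(13)-trien-12,6-olide (1E,4Z)
Product: 24 (3R,6R,7S,8R,10R)-3-acetoxy-8,10-dihydroxygermacra-1(2),4,11(13)-trien-12,6-olide (1E,4Z), via alkoxyborohydride 23 (not isolated)
Conditions: Me4NBH(OAc)3 (6 equiv), MeCN/AcOH (1:1), −30 to −20 °C; aq. potassium sodium tartrate
Reagents that add atoms: none
Why: Evans–Saksena reduction: the tertiary C10 hydroxyl exchanges onto boron (23) and hydride is delivered intramolecularly through a chair transition state to the Si face of the C8 ketone, which should give the 1,3-anti diol, that is 8R.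

**Step 14**
Reactants: 24 (3R,6R,7S,8R,10R)-3-acetoxy-8,10-dihydroxygermacra-1(2),4,11(13)-trien-12,6-olide (1E,4Z); 25 angelic acid
Product: 27 (3R,6R,7S,8R,10R)-3-acetoxy-8-angeloyloxy-10-hydroxygermacra-1(2),4,11(13)-trien-12,6-olide (1E,4Z), via mixed anhydride 26 (not isolated)
Conditions: 25, 2,4,6-trichlorobenzoyl chloride, Et3N, toluene, rt; then 24, toluene, 80 °C (no DMAP)
Reagents that add atoms: none
Why: Yamaguchi-type acylation of the only secondary hydroxyl (the tertiary C10 hydroxyl is too hindered to react) with the preformed mixed anhydride 26, without a nucleophilic catalyst, should transfer the (Z)-2-methylbut-2-enoyl group without isomerisation to the E (tigloyl) ester.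

**Compound list**

1 | methyl propiolate (methyl prop-2-ynoate) | C#CC(=O)OC | starting material
2 | acrolein (prop-2-enal) | C=CC=O | starting material
3 | methylzinc alkynylide of 1 [methyl 3-(methylzincio)prop-2-ynoate] | C[Zn]C#CC(=O)OC | intermediate
4 | methyl (4R)-4-hydroxyhex-5-en-2-ynoate | C=C[C@@H](O)C#CC(=O)OC | intermediate
5 | methyl (2Z,4R)-4-hydroxy-3-methylhexa-2,5-dienoate | C=C[C@@H](O)/C(C)=C\C(=O)OC | intermediate
6 | (5R)-5-ethenyl-4-methylfuran-2(5H)-one | C=C[C@H]1OC(=O)C=C1C | intermediate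
7 | 2-ethenyl-2-methyl-1,3-dioxolane | C=CC1(C)OCCO1 | starting material
8 | (5R)-4-methyl-5-[(E)-2-(2-methyl-1,3-dioxolan-2-yl)ethenyl]furan-2(5H)-one | CC1(/C=C/[C@H]2OC(=O)C=C2C)OCCO1 | intermediate
9 | (5R)-4-methyl-5-[(E)-2-(2-methyl-1,3-dioxolan-2-yl)ethenyl]-2,5-dihydrofuran-2-ol (both anomers) | CC1(/C=C/[C@H]2OC(O)C=C2C)OCCO1 | intermediate
10 | methyl acrylate | C=CC(=O)OC | starting material
11 | (S)-2,2-dimethyl-1,3-dioxolane-4-carbaldehyde | O=C[C@@H]1COC(C)(C)O1 | starting material
12 | methyl 2-{[(4S)-2,2-dimethyl-1,3-dioxolan-4-yl](hydroxy)methyl}prop-2-enoate (both carbinol epimers) | C=C(C(=O)OC)C(O)[C@@H]1COC(C)(C)O1 | intermediate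
13 | methyl (2Z)-2-(bromomethyl)-3-[(4R)-2,2-dimethyl-1,3-dioxolan-4-yl]prop-2-enoate | COC(=O)/C(CBr)=C/[C@@H]1COC(C)(C)O1 | intermediate
14 | {(2Z)-3-[(4R)-2,2-dimethyl-1,3-dioxolan-4-yl]-2-(methoxycarbonyl)prop-2-enyl}indium dibromide | COC(=O)/C(C[In](Br)Br)=C/[C@@H]1COC(C)(C)O1 | intermediate
15 | methyl (3R,4R,5Z,7R,8E)-3-[(4R)-2,2-dimethyl-1,3-dioxolan-4-yl]-4,7-dihydroxy-6-methyl-2-methylidene-9-(2-methyl-1,3-dioxolan-2-yl)nona-5,8-dienoate | COC(=O)C(=C)[C@@H]([C@@H]1COC(C)(C)O1)[C@H](O)/C=C(/C)[C@H](O)/C=C/C1(C)OCCO1 | intermediate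
16 | (4R,5R)-4-[(4R)-2,2-dimethyl-1,3-dioxolan-4-yl]-5-[(1Z,3R,4E)-3-hydroxy-2-methyl-5-(2-methyl-1,3-dioxolan-2-yl)penta-1,4-dienyl]-3-methylideneoxolan-2-one | C=C1C(=O)O[C@H](/C=C(/C)[C@H](O)/C=C/C2(C)OCCO2)[C@@H]1[C@@H]3COC(C)(C)O3 | intermediate
17 | (4R,5R)-5-[(1Z,3R,4E)-3-acetoxy-2-methyl-5-(2-methyl-1,3-dioxolan-2-yl)penta-1,4-dienyl]-4-[(4R)-2,2-dimethyl-1,3-dioxolan-4-yl]-3-methylideneoxolan-2-one | C=C1C(=O)O[C@H](/C=C(/C)[C@H](OC(C)=O)/C=C/C2(C)OCCO2)[C@@H]1[C@@H]3COC(C)(C)O3 | intermediate
18 | (4S,5R)-5-[(1Z,3R,4E)-3-acetoxy-2-methyl-6-oxohepta-1,4-dienyl]-4-[(1R)-1,2-dihydroxyethyl]-3-methylideneoxolan-2-one | C=C1C(=O)O[C@H](/C=C(/C)[C@H](OC(C)=O)/C=C/C(C)=O)[C@@H]1[C@@H](O)CO | intermediate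
19 | (4S,5R)-5-[(1Z,3R,4E)-3-acetoxy-2-methyl-6-oxohepta-1,4-dienyl]-4-[(1R)-2-bromo-1-hydroxyethyl]-3-methylideneoxolan-2-one | C=C1C(=O)O[C@H](/C=C(/C)[C@H](OC(C)=O)/C=C/C(C)=O)[C@@H]1[C@@H](O)CBr | intermediate
20 | (4R,5R)-5-[(1Z,3R,4E)-3-acetoxy-2-methyl-6-oxohepta-1,4-dienyl]-4-(bromoacetyl)-3-methylideneoxolan-2-one | C=C1C(=O)O[C@H](/C=C(/C)[C@H](OC(C)=O)/C=C/C(C)=O)[C@@H]1C(=O)CBr | intermediate
21 | O-(diiodosamario) enolate of 20 (trivalent samarium enolate at C8=C9) | C=C1C(=O)O[C@H](/C=C(/C)[C@H](OC(C)=O)/C=C/C(C)=O)[C@@H]1C(=C)O[Sm](I)I | intermediate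
22 | (3R,6R,7R,10R)-3-acetoxy-10-hydroxy-8-oxogermacra-1(2),4,11(13)-trien-12,6-olide (1E,4Z) | C=C1C(=O)O[C@@H]2/C=C(/C)[C@H](OC(C)=O)/C=C/[C@](C)(O)CC(=O)[C@H]12 | intermediate
23 | tetramethylammonium O10-(diacetoxyhydridoborate) of 22 | C=C1C(=O)O[C@@H]2/C=C(/C)[C@H](OC(C)=O)/C=C/[C@](C)(O[BH-](OC(C)=O)OC(C)=O)CC(=O)[C@H]12.C[N+](C)(C)C | intermediate
24 | (3R,6R,7S,8R,10R)-3-acetoxy-8,10-dihydroxygermacra-1(2),4,11(13)-trien-12,6-olide (1E,4Z) | C=C1C(=O)O[C@@H]2/C=C(/C)[C@H](OC(C)=O)/C=C/[C@](C)(O)C[C@@H](O)[C@H]12 | intermediate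
25 | angelic acid [(2Z)-2-methylbut-2-enoic acid] | C/C=C(C)\C(=O)O | starting material
26 | (2Z)-2-methylbut-2-enoic 2,4,6-trichlorobenzoic anhydride | C/C=C(C)\C(=O)OC(=O)c1c(Cl)cc(Cl)cc1Cl | intermediate
27 | (3R,6R,7S,8R,10R)-3-acetoxy-8-angeloyloxy-10-hydroxygermacra-1(2),4,11(13)-trien-12,6-olide (1E,4Z) | C=C1C(=O)O[C@@H]2/C=C(/C)[C@H](OC(C)=O)/C=C/[C@](C)(O)C[C@@H](OC(=O)/C(C)=C\C)[C@H]12 | target

**Step count**

Total step count: 14 (steps 1–4 and steps 5–6 converge at step 7). Longest linear sequence: 12 steps (steps 1–4, then 7–14).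

**Steps most likely to fail**

Step 12. The ring closure may be slower than proton transfer within the samarium enolate, so regiochemical integrity is lost and the lactone oxygen is then eliminated; the facial selectivity at C10 may also be poor. The fallback is an intramolecular nitrile oxide–olefin cycloaddition, with the isoxazoline as a masked aldol. It sets out from 18 and comes back to the route at 22. Glycol cleavage of 18 with NaIO4 in THF/H2O gives the C8 aldehyde F1, C9 being lost. Hydroxylamine hydrochloride with NaOAc condenses selectively with the aldehyde to give the aldoxime F2. Takai–Lombardo methylenation (Zn, CH2Br2, TiCl4, THF) of the methyl ketone gives the 2-methyl-1,3-diene oxime F3, whose new terminal CH2 is the future C9. NaOCl in CH2Cl2 under high dilution oxidises the oxime to the nitrile oxide F4, which should add across the 1,1-disubstituted diene terminus to give the bridged isoxazoline F5 (C8–C9 and O–C10 bonds, C10 set by a concerted, non-chelated transition state). Mo(CO)6 in wet acetonitrile cleaves the N–O bond, and hydrolysis of the β-hydroxy imine returns 22.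

Step 7. The lactol may dehydrate to the aromatic furan under the Lewis-acidic aqueous conditions, and the control of the aldehyde face by the dioxolane stereocentre may erode. The fallback is a thermal allylboration with a preformed reagent. It sets out from 13 and 9 and comes back at 16. Palladium-catalysed borylation of 13 (B2pin2, Pd2(dba)3, DMSO) gives the allylboronate F6 with the double-bond geometry retained. Heating F6 with 9 in toluene should effect allylboration through a closed chair transition state under neutral, anhydrous conditions (syn adduct). The boron alkoxide of 15 lactonises on work-up to 16.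

Step 14. The angeloyl group may isomerise to the tigloyl group (Z to E) during activation, and the hindered C8 hydroxyl may acylate sluggishly. The fallback builds the Z double bond on the ester. It sets out from 24 and comes back at 27. Steglich esterification of 24 with 2-[bis(2,2,2-trifluoroethoxy)phosphoryl]propanoic acid (DCC, DMAP, CH2Cl2) gives the phosphonate ester F7. Still–Gennari olefination of F7 with acetaldehyde (KN(SiMe3)2, 18-crown-6, THF, −78 °C) should give the Z-configured 2-methylbut-2-enoate 27.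

**Further compounds**

F1 | step 12 | (2R,3R)-2-[(1Z,3R,4E)-3-acetoxy-2-methyl-6-oxohepta-1,4-dienyl]-4-methylidene-5-oxooxolane-3-carbaldehyde | C=C1C(=O)O[C@H](/C=C(/C)[C@H](OC(C)=O)/C=C/C(C)=O)[C@@H]1C=O
F2 | step 12 | (4S,5R)-5-[(1Z,3R,4E)-3-acetoxy-2-methyl-6-oxohepta-1,4-dienyl]-4-[(hydroxyimino)methyl]-3-methylideneoxolan-2-one | C=C1C(=O)O[C@H](/C=C(/C)[C@H](OC(C)=O)/C=C/C(C)=O)[C@@H]1C=NO
F3 | step 12 | (4S,5R)-5-[(1Z,3R,4E)-3-acetoxy-2,6-dimethylhepta-1,4,6-trienyl]-4-[(hydroxyimino)methyl]-3-methylideneoxolan-2-one | C=C1C(=O)O[C@H](/C=C(/C)[C@H](OC(C)=O)/C=C/C(C)=C)[C@@H]1C=NO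
F4 | step 12 | nitrile oxide of F3 (C8 nitrile N-oxide) | C=C1C(=O)O[C@H](/C=C(/C)[C@H](OC(C)=O)/C=C/C(C)=C)[C@@H]1C#[N+][O-]
F5 | step 12 | bridged isoxazoline (C8=N–O–C10) of the (3R,6R,7S,10R)-3-acetoxygermacra-1(2),4,11(13)-trien-12,6-olide skeleton | C=C1C(=O)O[C@@H]2/C=C(/C)[C@H](OC(C)=O)/C=C/[C@@]3(C)CC(=NO3)[C@H]12
F6 | step 7 | methyl (2E)-3-[(4R)-2,2-dimethyl-1,3-dioxolan-4-yl]-2-[(4,4,5,5-tetramethyl-1,3,2-dioxaborolan-2-yl)methyl]prop-2-enoate (same geometry as 13) | COC(=O)/C(CB1OC(C)(C)C(C)(C)O1)=C/[C@@H]1COC(C)(C)O1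
F7 | step 14 | 8-O-{2-[bis(2,2,2-trifluoroethoxy)phosphoryl]propanoyl} derivative of 24 | C=C1C(=O)O[C@@H]2/C=C(/C)[C@H](OC(C)=O)/C=C/[C@](C)(O)C[C@@H](OC(=O)C(C)P(=O)(OCC(F)(F)F)OCC(F)(F)F)[C@H]12
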